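## The problem

Compound 20 is a (2S)-flavanone. Ring C, a dihydropyranone, is fused to ring A through C4a and C8a and carries ring B on C2. Ring A is a phloroglucinol with free hydroxyls on C5 and C7 and a prenyl group on C6 between them. Ring B carries a prenyl group on C2', a hydroxyl on C3' and a methoxy group on C4', so its prenyl group sits in the crowded position next to the ring junction. C2 is the only stereocentre, and nothing else in the molecule can direct it. It is labile, because the C2–O1 bond lies β to the C4 ketone and opens reversibly to the 2'-hydroxychalcone under base, and more slowly under acid or heat. Each prenyl alkene lies ortho to a phenol, so strong acid threatens chroman formation, hydrogenation would saturate the side chains, and electrophiles have to be kept away from them. In ring A the question of prenyl on C6 or on C8 is really the question of which phloroglucinol oxygen becomes O1. The enabling feature is that C4 is an isolated carbonyl carbon between C4a and C3, and at the flavone level C2–C3 has the oxidation state of an alkyne. C4 can therefore come from carbon monoxide, inserted between an ortho-iodophenol and an arylacetylene. The ring A phenol whose free hydroxyl is para to the prenyl group is symmetric, so iodination at either ortho carbon gives one iodophenol in which O1, C4a and C6 are already defined.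

## Retrosynthesis

**From 20 to 19.** The three phenols are masked as methoxymethyl ethers, so the last cut is at three O–CH2 bonds of tri-ether 19. Acetal ethers are chosen over benzyl ethers, whose hydrogenolysis would reduce the prenyl groups, and over silyl ethers, which would not survive the organolithium and hot amine steps. On ring A the acetal oxygens also direct the metalation that installs the prenyl group. The forward reaction has to be a mild acidolysis that spares the alkenes and C2.

**From 19 to 17.** The C2–H and C3–H bonds are removed, which leads back to the flat flavone 17. The neighbouring option, closing ring C at the flavanone oxidation level through a chalcone, would put C2 through the basic equilibrium that racemises it. Flavone 17 has no stereocentre to lose and tolerates the conditions of ring construction. The forward reaction is an enantioselective conjugate hydride addition to C2. It must leave two trisubstituted alkenes untouched, which rules out hydrogenation and points to a chiral copper hydride. The enolate is held as silyl enol ether 18 until work-up.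

**From 17 to 8, 13 and 14 (key disconnection).** Three bonds are cut: C4a–C4, C3–C4 and O1–C2. This gives iodophenol 8, arylacetylene 13 and carbon monoxide 14. Other flavone constructions fit this molecule less well:
- a Baker–Venkataraman sequence ends in an acid cyclodehydration next to prenyl groups;
- oxidative cyclisation of a chalcone uses electrophilic iodine or selenium on a substrate with two alkenes.

The carbonylative route runs under basic, reducing conditions and is convergent. Each of the two fragments carries one prenyl group already in place. The forward reaction must take up CO before the alkyne, and the intermediate ynone 15 must close 6-endo. A secondary amine ensures this by way of enaminone 16.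

**From 8 back to 1.** The C4a–I bond is cut to give symmetric phenol 7. Its two ortho carbons are equivalent, so the iodination poses no regiochemical question. The free hydroxyl of 7 is exposed from silyl ether 6. The prenyl C–C bond of 6 is cut between the ring carbon flanked by the two acetal oxygens and the allylic CH2, which leads to aryllithium 5 and prenyl bromide 4. Aryllithium 5 comes from silyl ether 3 by metalation at the one position activated by both acetal groups. Silyl ether 3 comes from bis-ether 2 and this from phloroglucinol 1. Direct C-prenylation of a phloroglucinol phenoxide would place the side chain ortho to the free oxygen, which is the wrong pattern. The directed metalation places it para to the oxygen that must stay free.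

**From 13 back to 9.** The alkyne is cut to aldehyde 12 by a one-carbon homologation. The C2'–CH2 bond of 12 is cut to aryl bromide 10 and prenylboronate 11. Bromide 10 is the methoxymethyl ether of commercial 2-bromo-3-hydroxy-4-methoxybenzaldehyde 9, which already has all four ring B substituents in the right order. The forward coupling must join the allyl unit at its unsubstituted end.

## Roads not taken

**Alternative 1:** Double aromatic Claisen rearrangement on the natural flavanone. The cut is at both aryl–CH2 bonds of the prenyl groups, leading back to (S)-hesperetin A1. In the forward sense the 7-O-silyl-5,3'-bis(1,1-dimethylallyl) ether A2 is heated, both allyl groups migrate with inversion, and the 7-O-silyl ether A3 of the target results.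
- Merits: this is the shortest road. It buys the whole skeleton and, if A1 is enantiopure, the stereocentre as well. In step count it is better than the chosen plan.
- Weak points: the tertiary allyl ether has to be made on the C5 hydroxyl, which is hydrogen-bonded to the ketone and poorly nucleophilic. The ring B ether can only migrate to the crowded C2', or by way of the blocked C4' to C6'. The rearrangement heats a flavanone whose C2 opens thermally. Ortho-prenylphenols formed at high temperature tend to cyclise. The enantiomeric purity of A1 from glycoside hydrolysis would also have to be secured first.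
- Comparison: the chosen plan is longer but places each prenyl group by an unambiguous C–C bond formation and does not expose C2 to heat.

**Alternative 2:** Ring B built from a furan. The cut is at C2'–C3' and C1'–C6' of ring B. In the forward sense 3-methoxyfuran A4 and the prenylated alkynoate A5 undergo a [4+2] cycloaddition, and the oxygen-bridged adduct opens to the phenol ester A6.
- Merits: the position of the prenyl group next to the C3' oxygen is written into the alkyne, so no allyl transposition can occur. In that respect it is cleaner than a cross-coupling.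
- Weak points: it builds only ring B, which commercial 9 already supplies fully substituted. Furan cycloadditions to alkynes with a single ester are slow and reversible. The acid-promoted opening takes place beside a prenyl alkene. A6 still needs several steps before it can be joined to ring A, and ring C and C2 remain unsolved.
- Comparison: the chosen plan reaches the ring B fragment in three steps from 9 and accepts one regioselective allyl coupling as the price.

**Alternative 3:** Ring C closed by Friedel–Crafts acylation. The cut is at C4–C4a. In the forward sense the acid chloride of the (S)-3-aryl-3-aryloxypropanoic acid A7 acylates the symmetric ring A ortho to the ether oxygen and gives the tris-silyl flavanone A8.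
- Merits: it uses the same symmetry of ring A as the chosen plan. C2 can be set beforehand by established asymmetric chemistry, so no new method is needed. In that respect it is better.
- Weak points: the acylation needs a Lewis or strong protic acid. The substrate carries two prenyl alkenes, three aryl silyl ethers and a benzylic aryl ether at C2 that an electron-rich ring B helps to ionise. Racemisation, elimination to the cinnamate and cation–olefin reactions are all open. Making the benzylic ether by displacement on an electron-rich benzylic alcohol may itself erode the stereocentre.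
- Comparison: the chosen plan keeps every intermediate under basic or neutral, non-electrophilic conditions until the final deprotection, and sets C2 after the ring is closed.

Key step: step 9

Assumption: the face selectivity of the DTBM-SEGPHOS copper hydride is carried over from cyclic β,β-disubstituted enones, which points to the (S)-ligand for the 2S product; if the sense proves opposite, the (R)-ligand is used and nothing else changes.

## Route

Step 1
Reactants: 1 phloroglucinol (benzene-1,3,5-triol)
Product: 2 3,5-bis(methoxymethoxy)phenol
Conditions: MOMCl (2.0 equiv), i-Pr2NEt (2.5 equiv), DMF, 0 °C → rt; chromatographic separation from mono- and tris-ether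
Reagents that add atoms: chloromethyl methyl ether (MOMCl), COCCl
Why: Williamson-type O-alkylation of a phenol; the three hydroxyls are equivalent, so the bis-ether is obtained statistically from a cheap starting material and is separable by polarity.

Step 2
Reactants: 2 3,5-bis(methoxymethoxy)phenol
Product: 3 {[3,5-bis(methoxymethoxy)phenyl]oxy}tri(propan-2-yl)silane
Conditions: TIPSCl, imidazole, DMF, rt
Reagents that add atoms: chlorotri(propan-2-yl)silane (TIPSCl), CC(C)[Si](Cl)(C(C)C)C(C)C
Why: Standard silylation of a phenol; the bulky silyl ether resists butyllithium, is a poor metalation director, and is later removed by fluoride without touching the acetal ethers.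

Step 3
Reactants: 3 {[3,5-bis(methoxymethoxy)phenyl]oxy}tri(propan-2-yl)silane; 4 1-bromo-3-methylbut-2-ene (prenyl bromide)
Product: 6 {[3,5-bis(methoxymethoxy)-4-(3-methylbut-2-en-1-yl)phenyl]oxy}tri(propan-2-yl)silane, via aryllithium 5 (not isolated)
Conditions: n-BuLi (1.2 equiv), THF, 0 °C; CuI (10 mol %), then 4, −78 °C → rt
Reagents that add atoms: 1-bromo-3-methylbut-2-ene (compound 4), CC(C)=CCBr
Why: Directed ortho-metalation at the only carbon flanked by two coordinating acetal oxygens gives 5, and copper-mediated allylic substitution at the primary carbon of 4 gives the linear prenyl arene, as is usual for prenylation of lithiated resorcinol bis-acetals.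

Step 4
Reactants: 6 {[3,5-bis(methoxymethoxy)-4-(3-methylbut-2-en-1-yl)phenyl]oxy}tri(propan-2-yl)silane
Product: 7 3,5-bis(methoxymethoxy)-4-(3-methylbut-2-en-1-yl)phenol
Conditions: Bu4NF, THF, 0 °C; aq NH4Cl
Reagents that add atoms: none
Why: Fluoride cleavage of an aryl silyl ether; the acetal ethers and the alkene are inert, and the product is the symmetric phenol with its free hydroxyl para to the prenyl group.

Step 5
Reactants: 7 3,5-bis(methoxymethoxy)-4-(3-methylbut-2-en-1-yl)phenol
Product: 8 2-iodo-3,5-bis(methoxymethoxy)-4-(3-methylbut-2-en-1-yl)phenol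
Conditions: N-iodosuccinimide (1.0 equiv), DMF, −20 → 0 °C, dark
Reagents that add atoms: N-iodosuccinimide, O=C1CCC(=O)N1I
Why: Electrophilic aromatic iodination of a trioxygenated phenol, which is far more nucleophilic than the trisubstituted alkene; the two open ring positions are equivalent, and one equivalent of reagent at low temperature should stop at the mono-iodide.

Step 6
Reactants: 9 2-bromo-3-hydroxy-4-methoxybenzaldehyde
Product: 10 2-bromo-4-methoxy-3-(methoxymethoxy)benzaldehyde
Conditions: MOMCl, i-Pr2NEt, CH2Cl2, 0 °C → rt
Reagents that add atoms: chloromethyl methyl ether (MOMCl), COCCl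
Why: O-alkylation of a phenol; the acetal ether removes the acidic proton before the cross-coupling and matches the protecting groups of ring A.

Step 7
Reactants: 10 2-bromo-4-methoxy-3-(methoxymethoxy)benzaldehyde; 11 4,4,5,5-tetramethyl-2-(3-methylbut-2-en-1-yl)-1,3,2-dioxaborolane (prenylboronic acid pinacol ester)
Product: 12 4-methoxy-3-(methoxymethoxy)-2-(3-methylbut-2-en-1-yl)benzaldehyde
Conditions: PdCl2(IPent)(3-chloropyridine) (2 mol %; IPent = 1,3-bis[2,6-di(pentan-3-yl)phenyl]imidazol-2-ylidene), 5 M aq KOH, THF, 65 °C
Reagents that add atoms: 4,4,5,5-tetramethyl-2-(3-methylbut-2-en-1-yl)-1,3,2-dioxaborolane (compound 11), CC(C)=CCB1OC(C)(C)C(C)(C)O1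
Why: Suzuki–Miyaura allyl–aryl coupling in its α-selective form; the very bulky carbene ligand makes reductive elimination occur at the unsubstituted allyl terminus, and the ortho-formyl group speeds oxidative addition at the hindered C–Br bond.

Step 8
Reactants: 12 4-methoxy-3-(methoxymethoxy)-2-(3-methylbut-2-en-1-yl)benzaldehyde
Product: 13 1-ethynyl-4-methoxy-3-(methoxymethoxy)-2-(3-methylbut-2-en-1-yl)benzene
Conditions: dimethyl (1-diazo-2-oxopropyl)phosphonate, K2CO3, MeOH, 0 °C → rt
Reagents that add atoms: dimethyl (1-diazo-2-oxopropyl)phosphonate (Ohira–Bestmann reagent), COP(=O)(OC)C(=[N+]=[N-])C(C)=O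
Why: Ohira–Bestmann variant of the Seyferth–Gilbert homologation; mild carbonate in methanol converts a non-enolisable aryl aldehyde to the terminal alkyne without affecting the acetal ether or the alkene.

Step 9
Reactants: 8 2-iodo-3,5-bis(methoxymethoxy)-4-(3-methylbut-2-en-1-yl)phenol; 13 1-ethynyl-4-methoxy-3-(methoxymethoxy)-2-(3-methylbut-2-en-1-yl)benzene; 14 carbon monoxide
Product: 17 2-[4-methoxy-3-(methoxymethoxy)-2-(3-methylbut-2-en-1-yl)phenyl]-5,7-bis(methoxymethoxy)-6-(3-methylbut-2-en-1-yl)-4H-chromen-4-one, via ynone 15 (not isolated), via enaminone 16 (not isolated)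
Conditions: PdCl2(PPh3)2 (5 mol %), CO (20 bar), Et2NH, 110 °C, autoclave
Reagents that add atoms: carbon monoxide (compound 14), [C-]#[O+]
Why: Zerovalent palladium, formed from PdCl2(PPh3)2 under the reaction conditions, inserts into the C–I bond of 8; CO insertion gives the aroyl complex of divalent palladium, which takes up the amine-deprotonated alkyne 13 and eliminates reductively to ynone 15, so that C4a–C4 and C4–C3 are made at the metal. The closest known reaction type is this same copper-free carbonylative Sonogashira coupling of ortho-iodophenols with arylacetylenes in a secondary amine, which ends in flavones. Et2NH adds to C2 of 15 to give enaminone 16, and the ortho hydroxyl then displaces the amine at that carbon by addition–elimination. Ring C is thus closed through O1–C2 in a formal 6-endo-dig oxa-Michael mode. No stereocentre is formed. The step needs 6-endo closure and not 5-exo closure to the aurone; this is secured because the amine has already taken the β-carbon, so the phenol can only substitute there. It also needs CO insertion to precede alkynylation, which the electron-rich aryl–palladium bond and the CO pressure favour. The placement of the prenyl group on C6 is fixed by the constitution of 8, where an acetal ether, not a free hydroxyl, lies between the iodine-bearing carbon and the prenyl carbon.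

Step 10
Reactants: 17 2-[4-methoxy-3-(methoxymethoxy)-2-(3-methylbut-2-en-1-yl)phenyl]-5,7-bis(methoxymethoxy)-6-(3-methylbut-2-en-1-yl)-4H-chromen-4-one
Product: 19 (2S)-2-[4-methoxy-3-(methoxymethoxy)-2-(3-methylbut-2-en-1-yl)phenyl]-5,7-bis(methoxymethoxy)-6-(3-methylbut-2-en-1-yl)-2,3-dihydro-4H-chromen-4-one, via silyl enol ether 18 (not isolated)
Conditions: Cu(OAc)2 (5 mol %), (S)-DTBM-SEGPHOS (5.5 mol %), (EtO)2MeSiH (3 equiv), toluene, 0 °C → rt; then 1 M aq HCl, THF, 0 °C
Reagents that add atoms: none
Why: Proposed new method: the bisphosphine copper hydride (monovalent copper, formed from Cu(OAc)2 and the silane) should deliver hydride to C2 of the enone from the face selected by the ligand, which alone sets the 2S centre; the copper enolate is trapped by the silane as silyl enol ether 18, which protects the ketone from 1,2-reduction and the C2–O1 bond from β-elimination until the cold acidic work-up; the closest known reaction type is the asymmetric copper hydride conjugate reduction of β,β-disubstituted cyclic enones and of simple 2-substituted chromones, whereas a 2-aryl-5,7-dialkoxychromone with an ortho-substituted ring B has not been shown; isolated trisubstituted alkenes are not reduced by this catalyst.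

Step 11
Reactants: 19 (2S)-2-[4-methoxy-3-(methoxymethoxy)-2-(3-methylbut-2-en-1-yl)phenyl]-5,7-bis(methoxymethoxy)-6-(3-methylbut-2-en-1-yl)-2,3-dihydro-4H-chromen-4-one
Product: 20 (2S)-5,7-dihydroxy-2-[3-hydroxy-4-methoxy-2-(3-methylbut-2-en-1-yl)phenyl]-6-(3-methylbut-2-en-1-yl)-2,3-dihydro-4H-chromen-4-one
Conditions: 3 M aq HCl, MeOH, 40 °C
Reagents that add atoms: none
Why: Acid-catalysed acetal exchange of aryl methoxymethyl ethers with methanol, the usual final step for prenylated flavanones; the conditions are mild enough that the alkenes and the C2 centre should survive, and the C5 hydroxyl is stabilised by its hydrogen bond to the ketone.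

## Compound list

1 | phloroglucinol (benzene-1,3,5-triol) | Oc1cc(O)cc(O)c1 | starting material
2 | 3,5-bis(methoxymethoxy)phenol | COCOc1cc(O)cc(OCOC)c1 | intermediate
3 | {[3,5-bis(methoxymethoxy)phenyl]oxy}tri(propan-2-yl)silane | COCOc1cc(O[Si](C(C)C)(C(C)C)C(C)C)cc(OCOC)c1 | intermediate
4 | 1-bromo-3-methylbut-2-ene | CC(C)=CCBr | starting material
5 | [2,6-bis(methoxymethoxy)-4-{[tri(propan-2-yl)silyl]oxy}phenyl]lithium | COCOc1cc(O[Si](C(C)C)(C(C)C)C(C)C)cc(OCOC)c1[Li] | intermediate (not isolated)
6 | {[3,5-bis(methoxymethoxy)-4-(3-methylbut-2-en-1-yl)phenyl]oxy}tri(propan-2-yl)silane | COCOc1cc(O[Si](C(C)C)(C(C)C)C(C)C)cc(OCOC)c1CC=C(C)C | intermediate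
7 | 3,5-bis(methoxymethoxy)-4-(3-methylbut-2-en-1-yl)phenol | COCOc1cc(O)cc(OCOC)c1CC=C(C)C | intermediate
8 | 2-iodo-3,5-bis(methoxymethoxy)-4-(3-methylbut-2-en-1-yl)phenol | COCOc1cc(O)c(I)c(OCOC)c1CC=C(C)C | intermediate
9 | 2-bromo-3-hydroxy-4-methoxybenzaldehyde | COc1ccc(C=O)c(Br)c1O | starting material
10 | 2-bromo-4-methoxy-3-(methoxymethoxy)benzaldehyde | COCOc1c(OC)ccc(C=O)c1Br | intermediate
11 | 4,4,5,5-tetramethyl-2-(3-methylbut-2-en-1-yl)-1,3,2-dioxaborolane | CC(C)=CCB1OC(C)(C)C(C)(C)O1 | starting material
12 | 4-methoxy-3-(methoxymethoxy)-2-(3-methylbut-2-en-1-yl)benzaldehyde | COCOc1c(OC)ccc(C=O)c1CC=C(C)C | intermediate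
13 | 1-ethynyl-4-methoxy-3-(methoxymethoxy)-2-(3-methylbut-2-en-1-yl)benzene | COCOc1c(OC)ccc(C#C)c1CC=C(C)C | intermediate
14 | carbon monoxide | [C-]#[O+] | starting material
15 | 1-[6-hydroxy-2,4-bis(methoxymethoxy)-3-(3-methylbut-2-en-1-yl)phenyl]-3-[4-methoxy-3-(methoxymethoxy)-2-(3-methylbut-2-en-1-yl)phenyl]prop-2-yn-1-one | COCOc1cc(O)c(C(=O)C#Cc2ccc(OC)c(OCOC)c2CC=C(C)C)c(OCOC)c1CC=C(C)C | intermediate (not isolated)
16 | 3-(diethylamino)-1-[6-hydroxy-2,4-bis(methoxymethoxy)-3-(3-methylbut-2-en-1-yl)phenyl]-3-[4-methoxy-3-(methoxymethoxy)-2-(3-methylbut-2-en-1-yl)phenyl]prop-2-en-1-one (alkene geometry not defined) | CCN(CC)C(=CC(=O)c1c(O)cc(OCOC)c(CC=C(C)C)c1OCOC)c1ccc(OC)c(OCOC)c1CC=C(C)C | intermediate (not isolated)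
17 | 2-[4-methoxy-3-(methoxymethoxy)-2-(3-methylbut-2-en-1-yl)phenyl]-5,7-bis(methoxymethoxy)-6-(3-methylbut-2-en-1-yl)-4H-chromen-4-one | COc1ccc(-c2cc(=O)c3c(cc(OCOC)c(CC=C(C)C)c3OCOC)o2)c(CC=C(C)C)c1OCOC | intermediate
18 | (2S)-4-{[diethoxy(methyl)silyl]oxy}-2-[4-methoxy-3-(methoxymethoxy)-2-(3-methylbut-2-en-1-yl)phenyl]-5,7-bis(methoxymethoxy)-6-(3-methylbut-2-en-1-yl)-2H-chromene | COc1ccc([C@@H]2C=C(O[Si](C)(OCC)OCC)c3c(cc(OCOC)c(CC=C(C)C)c3OCOC)O2)c(CC=C(C)C)c1OCOC | intermediate (not isolated)
19 | (2S)-2-[4-methoxy-3-(methoxymethoxy)-2-(3-methylbut-2-en-1-yl)phenyl]-5,7-bis(methoxymethoxy)-6-(3-methylbut-2-en-1-yl)-2,3-dihydro-4H-chromen-4-one | COc1ccc([C@@H]2CC(=O)c3c(cc(OCOC)c(CC=C(C)C)c3OCOC)O2)c(CC=C(C)C)c1OCOC | intermediate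
20 | (2S)-5,7-dihydroxy-2-[3-hydroxy-4-methoxy-2-(3-methylbut-2-en-1-yl)phenyl]-6-(3-methylbut-2-en-1-yl)-2,3-dihydro-4H-chromen-4-one | COc1ccc([C@@H]2CC(=O)c3c(cc(O)c(CC=C(C)C)c3O)O2)c(CC=C(C)C)c1O | target

## Step count and risks

Total: 11 steps. Longest linear sequence: 8 steps (steps 1–5, then 9–11); the ring B branch has 3 steps (6–8).

**Step 10 (proposed new method).** The flavone is a vinylogous aryl ester deactivated by three oxygen donors, and C2 carries an aryl ring twisted by its ortho prenyl group. Hydride transfer may therefore be slow, facial discrimination may be poor, or the copper enolate may undergo β-elimination, opening ring C and losing the new centre. The fallback uses known chemistry and sets out from 17.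
- Conjugate hydride reduction with LiBH(s-Bu)3 in THF at −78 °C, as practised on chromones, gives the racemic flavanone F1.
- F1 is resolved kinetically by asymmetric transfer hydrogenation with the enantiomer of RhCl(Cp*)(TsDPEN) that reduces the (2R)-ketone faster (HCO2H, Et3N). This is an established resolution of flavanones. It converts the unwanted enantiomer into the cis-(2R,4R)-flavan-4-ol F2 and leaves the (2S)-ketone.
- The fallback returns to the route at 19, at the cost of at most half of the material.

**Step 9 (key step).** The aroyl-palladium intermediate may be captured by the secondary amine to give the amide instead of the ynone. Alkynylation may occur without CO insertion and lead to a benzofuran. Oxidative addition at the doubly ortho-substituted, electron-rich C–I bond may be slow. The fallback sets out from 7 and 13 and does not need iodide 8.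
- Ortho-formylation of 7 with MgCl2, Et3N and paraformaldehyde gives 6-hydroxy-2,4-bis(methoxymethoxy)-3-(3-methylbut-2-en-1-yl)benzaldehyde F3.
- Alkyne 13 is deprotonated with n-BuLi to the lithium acetylide F4. An excess of F4 adds to F3 to give the propargylic alcohol F5.
- MnO2 oxidises F5 to ynone 15, where the fallback returns to the route. Et2NH in ethanol then closes 15 to 17 through 16 as in the key step.

**Step 7.** Allyl transposition at palladium would give the 1,1-dimethylallyl isomer. Protodeboronation of 11 and base-induced disproportionation of the aldehyde are further loss channels. The fallback sets out from 10 and 4.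
- The aldehyde is masked with HC(OMe)3, MeOH and catalytic pyridinium tosylate as the dimethyl acetal F6.
- Bromine–lithium exchange with n-BuLi at −78 °C gives the aryllithium F7.
- Transmetalation with CuBr·SMe2 and alkylation with 4 give the prenylated acetal F8.
- Brief treatment with aqueous acid in acetone hydrolyses F8 to 12, where the fallback returns to the route.

**Step 11.** The freed phenols may add to the neighbouring prenyl alkenes under acid (chroman formation). C2 may partly racemise by acid-mediated opening and re-closure of ring C. Cleavage of the hindered C5 ether may be incomplete. The fallback sets out from 19 and avoids Brønsted acid.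
- TESOTf and 2,2'-bipyridyl in CH2Cl2 at 0 °C exchange each aryl methoxymethyl ether for a triethylsilyl ether and give the tris(triethylsilyl) ether F9.
- Et3N·3HF in THF removes the silyl groups and returns to the route at 20.

## Further compounds

F1 | step 10 | racemic 2-[4-methoxy-3-(methoxymethoxy)-2-(3-methylbut-2-en-1-yl)phenyl]-5,7-bis(methoxymethoxy)-6-(3-methylbut-2-en-1-yl)-2,3-dihydro-4H-chromen-4-one | COc1ccc(C2CC(=O)c3c(cc(OCOC)c(CC=C(C)C)c3OCOC)O2)c(CC=C(C)C)c1OCOC
F2 | step 10 | (2R,4R)-2-[4-methoxy-3-(methoxymethoxy)-2-(3-methylbut-2-en-1-yl)phenyl]-5,7-bis(methoxymethoxy)-6-(3-methylbut-2-en-1-yl)-3,4-dihydro-2H-chromen-4-ol | COc1ccc([C@H]2C[C@@H](O)c3c(cc(OCOC)c(CC=C(C)C)c3OCOC)O2)c(CC=C(C)C)c1OCOC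
F3 | step 9 | 6-hydroxy-2,4-bis(methoxymethoxy)-3-(3-methylbut-2-en-1-yl)benzaldehyde | COCOc1cc(O)c(C=O)c(OCOC)c1CC=C(C)C
F4 | step 9 | {[4-methoxy-3-(methoxymethoxy)-2-(3-methylbut-2-en-1-yl)phenyl]ethynyl}lithium | [Li]C#Cc1ccc(OC)c(OCOC)c1CC=C(C)C
F5 | step 9 | racemic 1-[6-hydroxy-2,4-bis(methoxymethoxy)-3-(3-methylbut-2-en-1-yl)phenyl]-3-[4-methoxy-3-(methoxymethoxy)-2-(3-methylbut-2-en-1-yl)phenyl]prop-2-yn-1-ol | COCOc1cc(O)c(C(O)C#Cc2ccc(OC)c(OCOC)c2CC=C(C)C)c(OCOC)c1CC=C(C)C
F6 | step 7 | 2-bromo-1-(dimethoxymethyl)-4-methoxy-3-(methoxymethoxy)benzene | COCOc1c(OC)ccc(C(OC)OC)c1Br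
F7 | step 7 | [6-(dimethoxymethyl)-3-methoxy-2-(methoxymethoxy)phenyl]lithium | COCOc1c(OC)ccc(C(OC)OC)c1[Li]
F8 | step 7 | 1-(dimethoxymethyl)-4-methoxy-3-(methoxymethoxy)-2-(3-methylbut-2-en-1-yl)benzene | COCOc1c(OC)ccc(C(OC)OC)c1CC=C(C)C
F9 | step 11 | (2S)-2-{4-methoxy-2-(3-methylbut-2-en-1-yl)-3-[(triethylsilyl)oxy]phenyl}-6-(3-methylbut-2-en-1-yl)-5,7-bis[(triethylsilyl)oxy]-2,3-dihydro-4H-chromen-4-one | COc1ccc([C@@H]2CC(=O)c3c(cc(O[Si](CC)(CC)CC)c(CC=C(C)C)c3O[Si](CC)(CC)CC)O2)c(CC=C(C)C)c1O[Si](CC)(CC)CC
A1 | alternative 1 | (S)-hesperetin | COc1ccc([C@@H]2CC(=O)c3c(O)cc(O)cc3O2)cc1O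
A2 | alternative 1 | (2S)-7-[(tert-butyldimethylsilyl)oxy]-2-{4-methoxy-3-[(2-methylbut-3-en-2-yl)oxy]phenyl}-5-[(2-methylbut-3-en-2-yl)oxy]-2,3-dihydro-4H-chromen-4-one | COc1ccc([C@@H]2CC(=O)c3c(OC(C)(C)C=C)cc(O[Si](C)(C)C(C)(C)C)cc3O2)cc1OC(C)(C)C=C
A3 | alternative 1 | (2S)-7-[(tert-butyldimethylsilyl)oxy]-5-hydroxy-2-[3-hydroxy-4-methoxy-2-(3-methylbut-2-en-1-yl)phenyl]-6-(3-methylbut-2-en-1-yl)-2,3-dihydro-4H-chromen-4-one | COc1ccc([C@@H]2CC(=O)c3c(cc(O[Si](C)(C)C(C)(C)C)c(CC=C(C)C)c3O)O2)c(CC=C(C)C)c1O
A4 | alternative 2 | 3-methoxyfuran | COc1ccoc1
A5 | alternative 2 | methyl 6-methylhept-5-en-2-ynoate | COC(=O)C#CCC=C(C)C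
A6 | alternative 2 | methyl 3-hydroxy-4-methoxy-2-(3-methylbut-2-en-1-yl)benzoate | COC(=O)c1ccc(OC)c(O)c1CC=C(C)C
A7 | alternative 3 | (3S)-3-{3,5-bis[(tert-butyldimethylsilyl)oxy]-4-(3-methylbut-2-en-1-yl)phenoxy}-3-{3-[(tert-butyldimethylsilyl)oxy]-4-methoxy-2-(3-methylbut-2-en-1-yl)phenyl}propanoic acid | COc1ccc([C@H](CC(=O)O)Oc2cc(O[Si](C)(C)C(C)(C)C)c(CC=C(C)C)c(O[Si](C)(C)C(C)(C)C)c2)c(CC=C(C)C)c1O[Si](C)(C)C(C)(C)C
A8 | alternative 3 | (2S)-5,7-bis[(tert-butyldimethylsilyl)oxy]-2-{3-[(tert-butyldimethylsilyl)oxy]-4-methoxy-2-(3-methylbut-2-en-1-yl)phenyl}-6-(3-methylbut-2-en-1-yl)-2,3-dihydro-4H-chromen-4-one | COc1ccc([C@@H]2CC(=O)c3c(cc(O[Si](C)(C)C(C)(C)C)c(CC=C(C)C)c3O[Si](C)(C)C(C)(C)C)O2)c(CC=C(C)C)c1O[Si](C)(C)C(C)(C)C
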